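## Retrosynthetic overview

- Last bond: C5–C1' of the farnesyl chain, by catalytic asymmetric dearomative allylation of 6,8-dihydroxy-3,5,7-trimethyl-1H-isochromen-1-one. The target is the C5-alkylated keto tautomer of this resorcinol, so its only stereocenter is set in the last step.
- Key disconnection: C5–C6 and C7–C8. The C6–C7 unit of a siloxyalkyne (CH3–C≡C–OSi) is inserted between C5 and C8 of methyl(pyranonyl)ketene by [2+2] cycloaddition, 4π ring opening and 6π ring closure onto C8a.
- Enabling feature: the carbocycle C4a–C5–C6–C7–C8–C8a carries oxygen at C6 and C8 (1,3) with C7–CH3 between them and is fused through C4a=C8a to the 2-pyranone ring. C8=O maps onto a ketene carbonyl and O–C6–C7–CH3 onto an ynol ether. The C3=C4 π bond of the 2-pyranone (C8a=C4a) is the third π bond of the electrocyclization.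
- Ring order: the 2-pyranone ring is bought (triacetic acid lactone); the carbocycle is the only ring formed, in the key step.
- The ketene precursor comes from triacetic acid lactone by deoxybromination, cross-coupling with a Reformatsky reagent, ester cleavage and acid chloride formation.

Key step: step 6

Remark: isochromene numbering is used for the bicycle and pyranone numbering for the monocyclic precursors; the sense of induction of the bisphosphine in step 9 cannot be taken from precedent, so the ligand antipode that furnishes the (5S)-product is the one used.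

## Route

Step 1
Reactants: 1 4-hydroxy-6-methyl-2H-pyran-2-one (triacetic acid lactone)
Product: 2 4-bromo-6-methyl-2H-pyran-2-one
Conditions: Bu4NBr, P2O5, toluene, 100 °C
Reagents that add atoms: tetrabutylammonium bromide, CCCC[N+](CCCC)(CCCC)CCCC.[Br-]
Why: The 4-hydroxyl is a vinylogous acid, so phosphorylation by P2O5 makes it a leaving group that bromide should displace by addition–elimination at C4 (deoxybromination of a vinylogous acid).

Step 2
Reactants: 2 4-bromo-6-methyl-2H-pyran-2-one; 3 tert-butyl 2-bromopropanoate (racemic)
Product: 5 tert-butyl 2-(6-methyl-2-oxo-2H-pyran-4-yl)propanoate (racemic), via Reformatsky reagent 4 (not isolated)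
Conditions: 3, Zn, Me3SiCl (cat.), THF, rt; then 2, Pd(dba)2 (2 mol%), P(t-Bu)3 (2 mol%), THF, rt
Reagents that add atoms: none
Why: Zinc insertion gives the Reformatsky reagent, and its cross-coupling with the vinylogous acyl bromide under zerovalent palladium catalysis (Negishi-type α-arylation of a zinc ester enolate) should leave the 2-pyranone untouched because the zinc enolate is weakly basic; the new stereocenter forms as a racemate and is erased in step 6.

Step 3
Reactants: 5 tert-butyl 2-(6-methyl-2-oxo-2H-pyran-4-yl)propanoate
Product: 6 2-(6-methyl-2-oxo-2H-pyran-4-yl)propanoic acid (racemic)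
Conditions: CF3CO2H, CH2Cl2, rt
Reagents that add atoms: none
Why: Acidolysis of the tert-butyl ester should free the acid at room temperature without base, which the lactone of the 2-pyranone would not tolerate.

Step 4
Reactants: 6 2-(6-methyl-2-oxo-2H-pyran-4-yl)propanoic acid
Product: 7 2-(6-methyl-2-oxo-2H-pyran-4-yl)propanoyl chloride (racemic)
Conditions: (COCl)2, DMF (cat.), CH2Cl2, 0 °C to rt; concentrated and used at once
Reagents that add atoms: oxalyl chloride, O=C(Cl)C(=O)Cl
Why: Standard acid chloride formation through the chloroiminium catalyst should proceed under neutral conditions that spare the pyranone.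

Step 5
Reactants: 8 propyne
Product: 11 triisopropyl(prop-1-yn-1-yloxy)silane, via 1-propynyllithium 9 (not isolated), via lithium propynolate 10 (not isolated)
Conditions: n-BuLi, THF, −78 °C; LiOOt-Bu (from t-BuOOH and LiN(SiMe3)2), −78 to 0 °C; i-Pr3SiOTf, −78 °C
Reagents that add atoms: tert-butyl hydroperoxide, CC(C)(C)OO; triisopropylsilyl trifluoromethanesulfonate, CC(C)[Si](C(C)C)(C(C)C)OS(=O)(=O)C(F)(F)F
Why: Oxidation of the lithium acetylide by lithium tert-butyl peroxide should give the lithium ynolate, which the bulky silyl triflate captures on oxygen (established siloxyalkyne synthesis).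

Step 6
Reactants: 7 2-(6-methyl-2-oxo-2H-pyran-4-yl)propanoyl chloride; 11 triisopropyl(prop-1-yn-1-yloxy)silane
Product: 16 8-hydroxy-3,5,7-trimethyl-6-(triisopropylsilyloxy)-1H-isochromen-1-one, via ketene 12 (not isolated), via cyclobutenone 13 (not isolated), via dienylketene 14 (not isolated), via cyclohexadienone 15 (not isolated)
Conditions: 11 (1.3 equiv), toluene, rt, i-Pr2NEt (1.2 equiv) added slowly; then 80–110 °C
Reagents that add atoms: none
Why: Dehydrochlorination of 7 gives ketene 12, whose carbonyl carbon (future C8) should bond to the methyl-bearing carbon of 11 (C7) while its α-carbon (C5) bonds to the oxygen-bearing carbon (C6), a [2+2] cycloaddition that makes both key bonds and gives the strained cyclobutenone 13. On heating, reversible 4π-electrocyclic opening of the C5–C8 bond gives dienylketene 14, and the isomer with the pyranonyl group cis to the ketene arm should close by thermal disrotatory 6π-electrocyclization of C8 onto pyranone C3 (C8a), the only ring closure of the step, to give 15, which tautomerizes to phenol 16. The closest known reaction type is the Danheiser benzannulation of ketenes and vinylketenes with alkoxy- and siloxyalkynes, including its aryl- and heteroarylketene variants. No stereocenter survives, since C5 of 13 and C8a of 15 are transient and racemic. The step needs the right orientation of the [2+2] addition, secured by the polarization of the ynol ether against the ketene, and closure at pyranone C3 and not C5, secured because only the C3=C4 π bond is conjugated with the dienylketene as its third double bond. Slow addition of the base beside excess 11 should hold the ketene concentration low against dimerization, and the 8-OH of 16, hydrogen-bonded to the lactone carbonyl, should be a poor trap for ketene.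

Step 7
Reactants: 16 8-hydroxy-3,5,7-trimethyl-6-(triisopropylsilyloxy)-1H-isochromen-1-one
Product: 17 6,8-dihydroxy-3,5,7-trimethyl-1H-isochromen-1-one
Conditions: Bu4NF, AcOH, THF, 0 °C
Reagents that add atoms: none
Why: Fluoride should cleave the aryl silyl ether within minutes, and the acetic acid buffer keeps the medium from opening the lactone.

Step 8
Reactants: 18 (2E,6E)-farnesol
Product: 19 (2E,6E)-farnesyl methyl carbonate
Conditions: ClCO2Me, pyridine, CH2Cl2, 0 °C
Reagents that add atoms: methyl chloroformate, COC(=O)Cl
Why: Acylation of the primary allylic alcohol should give the carbonate without touching the trisubstituted alkenes.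

Step 9
Reactants: 17 6,8-dihydroxy-3,5,7-trimethyl-1H-isochromen-1-one; 19 (2E,6E)-farnesyl methyl carbonate
Product: 21 (5S)-8-hydroxy-3,5,7-trimethyl-5-[(2E,6E)-3,7,11-trimethyldodeca-2,6,10-trien-1-yl]-1H-isochromene-1,6(5H)-dione (5-farnesyl-isochromene), via dilithium diphenoxide 20 (not isolated)
Conditions: 17, LiN(SiMe3)2 (2.0 equiv), THF, −78 to 0 °C; then Pd2(dba)3·CHCl3 (2.5 mol%), N,N'-(trans-cyclohexane-1,2-diyl)bis[2-(diphenylphosphanyl)benzamide] (7.5 mol%, the antipode that gives (5S)-21), 19 (1.0 equiv), 0 °C; aq. NH4Cl
Reagents that add atoms: none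
Why: Proposed new method: ionization of carbonate 19 by the zerovalent palladium–bisphosphine complex gives a cationic π-farnesylpalladium species, which the dilithium diphenoxide 20 should attack from outside the metal at the unsubstituted CH2 terminus (linear chain, 2E geometry kept) through C5, the ring carbon whose pyramidalization relieves the peri strain between 5-CH3 and H-4 while C7 lies shielded between two lithium-bound oxygens, so that the dienone formed is the lithium salt of 21 itself, a stabilized vinylogous carboxylate that should resist a second allylation; the chiral pocket of the ligand distinguishes the two faces of the planar nucleophile at C5 and thereby sets the (5S)-quaternary center; the closest known reaction types are the palladium-catalyzed asymmetric allylic dearomatization of naphthols, the palladium-catalyzed asymmetric linear prenylation and geranylation of oxindoles, and the uncatalyzed dearomative C-farnesylation of 3,5-dimethylorsellinate ester dianions at the corresponding carbon.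

## Compound list

1 | 4-hydroxy-6-methyl-2H-pyran-2-one (triacetic acid lactone) | Cc1cc(O)cc(=O)o1 | starting material
2 | 4-bromo-6-methyl-2H-pyran-2-one | Cc1cc(Br)cc(=O)o1 | intermediate
3 | tert-butyl 2-bromopropanoate (racemic) | CC(Br)C(=O)OC(C)(C)C | starting material
4 | bromo(1-tert-butoxy-1-oxopropan-2-yl)zinc (Reformatsky reagent, racemic) | CC([Zn]Br)C(=O)OC(C)(C)C | intermediate
5 | tert-butyl 2-(6-methyl-2-oxo-2H-pyran-4-yl)propanoate (racemic) | CC(C(=O)OC(C)(C)C)c1cc(C)oc(=O)c1 | intermediate
6 | 2-(6-methyl-2-oxo-2H-pyran-4-yl)propanoic acid (racemic) | CC(C(=O)O)c1cc(C)oc(=O)c1 | intermediate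
7 | 2-(6-methyl-2-oxo-2H-pyran-4-yl)propanoyl chloride (racemic) | CC(C(=O)Cl)c1cc(C)oc(=O)c1 | intermediate
8 | propyne | CC#C | starting material
9 | 1-propynyllithium | [Li]C#CC | intermediate
10 | lithium prop-1-yn-1-olate | CC#C[O-].[Li+] | intermediate
11 | triisopropyl(prop-1-yn-1-yloxy)silane | CC#CO[Si](C(C)C)(C(C)C)C(C)C | intermediate
12 | methyl(6-methyl-2-oxo-2H-pyran-4-yl)ketene | CC(=C=O)c1cc(C)oc(=O)c1 | intermediate
13 | 2,4-dimethyl-4-(6-methyl-2-oxo-2H-pyran-4-yl)-3-(triisopropylsilyloxy)cyclobut-2-en-1-one (racemic) | CC1=C(O[Si](C(C)C)(C(C)C)C(C)C)C(C)(c2cc(C)oc(=O)c2)C1=O | intermediate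
14 | (E)-2,4-dimethyl-4-(6-methyl-2-oxo-2H-pyran-4-yl)-3-(triisopropylsilyloxy)buta-1,3-dien-1-one (pyranonyl cis to the ketene arm) | O=C=C(C)/C(O[Si](C(C)C)(C(C)C)C(C)C)=C(/C)c1cc(C)oc(=O)c1 | intermediate
15 | 3,5,7-trimethyl-6-(triisopropylsilyloxy)-1H-isochromene-1,8(8aH)-dione (racemic) | CC1=CC2=C(C)C(O[Si](C(C)C)(C(C)C)C(C)C)=C(C)C(=O)C2C(=O)O1 | intermediate
16 | 8-hydroxy-3,5,7-trimethyl-6-(triisopropylsilyloxy)-1H-isochromen-1-one | Cc1cc2c(C)c(O[Si](C(C)C)(C(C)C)C(C)C)c(C)c(O)c2c(=O)o1 | intermediate
17 | 6,8-dihydroxy-3,5,7-trimethyl-1H-isochromen-1-one | Cc1cc2c(C)c(O)c(C)c(O)c2c(=O)o1 | intermediate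
18 | (2E,6E)-farnesol | CC(C)=CCC/C(C)=C/CC/C(C)=C/CO | starting material
19 | (2E,6E)-farnesyl methyl carbonate | CC(C)=CCC/C(C)=C/CC/C(C)=C/COC(=O)OC | intermediate
20 | dilithium 3,5,7-trimethyl-1-oxo-1H-isochromene-6,8-diolate | Cc1cc2c(C)c([O-])c(C)c([O-])c2c(=O)o1.[Li+].[Li+] | intermediate
21 | (5S)-8-hydroxy-3,5,7-trimethyl-5-[(2E,6E)-3,7,11-trimethyldodeca-2,6,10-trien-1-yl]-1H-isochromene-1,6(5H)-dione | CC(C)=CCC/C(C)=C/CC/C(C)=C/C[C@]1(C)C(=O)C(C)=C(O)c2c1cc(C)oc2=O | target

## Step count and risks

Total step count: 9. Longest linear sequence: 7 steps (steps 1, 2, 3, 4, 6, 7 and 9); steps 5 and 8 make the two side fragments.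

**Step 9 (highest risk).** The allylation may lose regiocontrol (attack through C7 or through oxygen). The π-allyl intermediate may isomerize and erode the 2E geometry. The ligand may discriminate the two faces of the flat dianion poorly. The fallback sets out from 17 and gives up catalytic stereocontrol in favor of resolution. The dianion from 17 and LiN(SiMe3)2 (2.0 equiv, THF, 0 °C) would be alkylated without catalyst by (2E,6E)-farnesyl bromide, the dearomative C-alkylation known for 3,5-dimethylorsellinate ester dianions. This should give racemic 8-hydroxy-3,5,7-trimethyl-5-[(2E,6E)-farnesyl]-1H-isochromene-1,6(5H)-dione F1. Its enantiomers would be separated by preparative HPLC on an amylose tris(3,5-dimethylphenylcarbamate) phase, and the (5S)-enantiomer is 21, where the fallback rejoins the route.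

**Step 6.** Dimerization of the ketene or its capture by the product phenol may outrun the [2+2] addition. The 6π closure onto the electron-poor pyranone π bond may also lag, so that material stays at the cyclobutenone stage. Should part of the material follow a direct [4+2] path instead, the silyl group would end on O8 and step 7 would still lead to 17. The fallback sets out from 7 and builds the ring by polar acylations. Compound 7 would acylate the lithium enolate of ethyl propanoate (LDA, THF, −78 °C, 2.2 equiv of enolate) to give ethyl 2-methyl-4-(6-methyl-2-oxo-2H-pyran-4-yl)-3-oxopentanoate F2. Concentrated H2SO4 at 0 °C to rt should then close the ring by acylation of pyranone C3 with the ester and aromatize it, as in the naphthalene-1,3-diol synthesis from 4-aryl-3-oxobutanoates. The fallback rejoins the route at 17, and step 7 is no longer needed.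

**Step 2.** Proton transfer from the acidic coupling product to the zinc enolate, or conjugate addition of the enolate to the pyranone, may stall the cross-coupling. The fallback sets out from 2 and uses addition–elimination instead of catalysis. Sodium diethyl methylmalonate (NaH, THF, 0 °C to rt) should displace the bromide at C4 to give diethyl 2-methyl-2-(6-methyl-2-oxo-2H-pyran-4-yl)malonate F3. Aqueous HCl in AcOH at 90 °C would hydrolyze it to 2-methyl-2-(6-methyl-2-oxo-2H-pyran-4-yl)malonic acid F4, which loses CO2 in the same pot. The fallback rejoins the route at 6, and step 3 is no longer needed.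

## Further compounds

F1 | step 9 | racemic 8-hydroxy-3,5,7-trimethyl-5-[(2E,6E)-3,7,11-trimethyldodeca-2,6,10-trien-1-yl]-1H-isochromene-1,6(5H)-dione | CC(C)=CCC/C(C)=C/CC/C(C)=C/CC1(C)C(=O)C(C)=C(O)c2c1cc(C)oc2=O
F2 | step 6 | ethyl 2-methyl-4-(6-methyl-2-oxo-2H-pyran-4-yl)-3-oxopentanoate | CCOC(=O)C(C)C(=O)C(C)c1cc(C)oc(=O)c1
F3 | step 2 | diethyl 2-methyl-2-(6-methyl-2-oxo-2H-pyran-4-yl)malonate | CCOC(=O)C(C)(C(=O)OCC)c1cc(C)oc(=O)c1
F4 | step 2 | 2-methyl-2-(6-methyl-2-oxo-2H-pyran-4-yl)malonic acid | CC(C(=O)O)(C(=O)O)c1cc(C)oc(=O)c1
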